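(The numbers in the tables were computed with constants of no real substance; scatter was added.)

The constants of this comparison were the charges: the violet and blue flasks held the same starting material and partner and differed in free catalyst.

| setting | amber | red | violet | blue |
|---|---|---|---|---|
| starting material | 0.0800 M | 0.0400 M | 0.0800 M | 0.0800 M |
| partner | 0.0960 M | 0.0560 M | 0.0960 M | 0.0960 M |
| free catalyst | 0.00160 M | 0.00160 M | 0.00320 M | 0.00560 M |
| time |  |  |  | 170 s |

- amber run (time / s: [target] / M): 6.1: 0.0017; 18: 0.0057; 35: 0.0083; 56: 0.0113; 80: 0.0139; 110: 0.0149; 140: 0.0164; 170: 0.0150
- red run (time / s: [target] / M): 6.1: 0.0010; 18: 0.0029; 35: 0.0038; 56: 0.0054; 80: 0.0056; 110: 0.0065; 140: 0.0068; 170: 0.0060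
- violet run (time / s: [target] / M): 6.1: 0.0038; 18: 0.0103; 35: 0.0170; 56: 0.0212; 80: 0.0236; 110: 0.0256; 140: 0.0266; 170: 0.0269

(standard deviation of a reading: 4 × 10⁻⁴ M)

- Overall: starting material + partner -> target, with free catalyst as catalyst.
- Constant volume, constant temperature.
- What is held in complexes is read along with the free species.
- An order is taken over about fifteen percent of the charge, up and down.

* the power of [free catalyst] that the first rate follows, about the charge of the amber run; measure it at two percent of starting material made into target
* target in the blue run at 170 s, as a share of the starting material charged

Starting material is the limiting reagent, yet the readings flatten well short of its charge. So I turned the question round and asked what the blue flask needed in order to finish by the asked time. I replaced the falling curve of starting material by its mean, halfway between charge and what remained.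

B = c(target) / (charged free catalyst × mean c(starting material))

The violet flask at the asked time read 126 /M. This is my turnover budget: target made per free catalyst charged, per unit of mean starting material. The amber flask read 129 /M, close to that. The red flask, with less starting material and less partner, read less, 101 /M.

To finish, the mean is half the charge, so the blue flask needed:

B = 357 /M

That is more than violet's budget, by a factor of 2.83, so I expected blue to stop short. Carrying violet's budget over:

B × charged free catalyst = 0.707
share made = 52.3 %

Carrying violet over by the logarithm for first order in starting material gave 51.2 %, so on that reckoning the mean cost 1.1 percentage points. Red's lower budget made me lean below both figures.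

The forecast gave 48 % for the blue flask, between 42 % and 54 %, and an order in free catalyst about the amber charge of 0.95, between 0.8 and 1.05, saying “The catalyst is dying, apparently first-order”. Its share differs from mine.

The blue flask gave 50.3 %, and the order in free catalyst about the amber charge came to 1.1; both stood within tolerance of the forecast.

    free catalyst + starting material ⇌ catalyst-substrate complex, settled at all times (23.90 /M)
    catalyst-substrate complex + partner → target + free catalyst + by-product (7.020 /M/s)
    free catalyst → spent catalyst (0.03040 /s)
    2 starting material ⇌ idle substrate dimer, settled at all times (57.50 /M)

The blue flask's budget came to 120 /M, less than the 357 /M it needed to finish. The path from free catalyst to spent catalyst and the joining of starting material into idle substrate dimer, acting together, held it there. The blue run without the path to spent catalyst reached 89.8 %, a budget of 291 /M, and the blue run without the dimer reached 77.7 %, a budget of 227 /M.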